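The chain is cut at C1–C2 and C6–C7. The key step exploits the local twofold symmetry of C2–C6, whose anti oxygens on C3 and C5 map onto the two homotopic oxirane rings of (2R,4R)-1,2:4,5-diepoxypentane, while benzylic C1 (on guaiacyl ring A) and C7 (on syringyl ring B) arrive as carbanionic dithiane carbons. In one flask the two lithiated aryl dithianes open the terminal oxirane carbons in turn, giving the full seven-carbon chain with both carbinol centres in place. The precursor set is the bis-epoxide, made in three steps by asymmetric hydrogenation, and two O-benzyl aryl dithianes; one Raney nickel treatment then strips sulfur and benzyl groups.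

Key step: step 7

Remark: the two carbinol carbons keep one spatial arrangement from 4 to 15; their descriptors read R,R in 4, 5, 12 and 14 and S,S in 15 only because the CIP ranking of the flanking CH2 groups changes (in 14 the CH2 next to the sulfur-bearing carbon outranks the central CH2); 6 is taken as a stock chemical.

Step 1
Reactants: 1 pentane-2,4-dione; 2 chloroacetyl chloride
Product: 3 1,5-dichloropentane-2,4-dione
Conditions: 2 (2.5 equiv), AlCl3 (3 equiv), PhNO2, 60 °C; ice/aq. HCl; distillation
Reagents that add atoms: none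
Why: AlCl3-promoted acyl exchange (Friedel–Crafts-type C-acylation of the diketone at C3 followed by retro-Claisen loss of acetyl chloride, twice over) is an established entry to this symmetrical bis(chloromethyl) diketone and is driven by escape of the volatile acetyl chloride.

Step 2
Reactants: 3 1,5-dichloropentane-2,4-dione
Product: 4 (2R,4R)-1,5-dichloropentane-2,4-diol
Conditions: H2 (85 bar), RuCl2[(S)-BINAP] (0.2 mol %), MeOH, 100 °C; recrystallisation
Reagents that add atoms: none
Why: Noyori asymmetric hydrogenation of a chelating 1,3-diketone, in which the (S)-BINAP ruthenium catalyst should reduce each carbonyl in the same absolute sense and so set both carbinol centres as R (the anti diol), with recrystallisation removing any meso isomer.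

Step 3
Reactants: 4 (2R,4R)-1,5-dichloropentane-2,4-diol
Product: 5 (2R,4R)-1,2:4,5-diepoxypentane
Conditions: KOH (powdered, 4 equiv), Et2O, rt; filtration, distillation
Reagents that add atoms: none
Why: double intramolecular Williamson etherification (3-exo-tet closure of each chlorohydrin) in which the alkoxide displaces the primary chloride, so neither carbinol C–O bond is broken and both R centres are retained.

Step 4
Reactants: 6 4-(benzyloxy)-3-methoxybenzaldehyde
Product: 7 2-[4-(benzyloxy)-3-methoxyphenyl]-1,3-dithiane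
Conditions: HS(CH2)3SH (1.1 equiv), I2 (10 mol %), CH2Cl2, rt
Reagents that add atoms: propane-1,3-dithiol, SCCCS
Why: iodine-catalysed dithioacetalisation of an aromatic aldehyde, mild enough to leave the aryl benzyl ether untouched.

Step 5
Reactants: 8 syringaldehyde
Product: 9 4-(benzyloxy)-3,5-dimethoxybenzaldehyde
Conditions: BnBr (1.2 equiv), K2CO3 (1.5 equiv), DMF, 60 °C
Reagents that add atoms: benzyl bromide, BrCc1ccccc1
Why: Williamson ether synthesis, the phenoxide of the acidic 2,6-dimethoxyphenol being alkylated cleanly by a benzylic bromide in DMF.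

Step 6
Reactants: 9 4-(benzyloxy)-3,5-dimethoxybenzaldehyde
Product: 10 2-[4-(benzyloxy)-3,5-dimethoxyphenyl]-1,3-dithiane
Conditions: HS(CH2)3SH (1.1 equiv), I2 (10 mol %), CH2Cl2, rt
Reagents that add atoms: propane-1,3-dithiol, SCCCS
Why: the same iodine-catalysed dithioacetalisation as in step 4, applied to the equally reactive syringyl aldehyde.

Step 7
Reactants: 7 2-[4-(benzyloxy)-3-methoxyphenyl]-1,3-dithiane; 5 (2R,4R)-1,2:4,5-diepoxypentane; 10 2-[4-(benzyloxy)-3,5-dimethoxyphenyl]-1,3-dithiane
Product: 14 (2R,4R)-1-{2-[4-(benzyloxy)-3-methoxyphenyl]-1,3-dithian-2-yl}-5-{2-[4-(benzyloxy)-3,5-dimethoxyphenyl]-1,3-dithian-2-yl}pentane-2,4-diol, via 2-lithio guaiacyl dithiane 11 (not isolated), via lithium epoxy alkoxide 12 (not isolated), via 2-lithio syringyl dithiane 13 (not isolated)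
Conditions: 7, n-BuLi (1.05 equiv), THF, −78 → −20 °C; slow inverse addition to 5 (4 equiv), THF, −78 → 0 °C; THF and excess 5 evaporated (0.1 mbar, ≤ 20 °C, cold trap, 5 recovered); THF, then 13 (1.3 equiv, from 10 and n-BuLi, THF, −78 → −20 °C), −78 → 0 °C; aq. NH4Cl
Reagents that add atoms: none
Why: n-BuLi removes the C2 proton of each 2-aryl-1,3-dithiane to give a carbanion stabilised by two sulfur atoms and the arene, and this carbanion opens an oxirane by SN2 attack at its unsubstituted CH2 carbon (Corey–Seebach umpolung alkylation, run twice on one twofold-symmetric bis-epoxide), forming C1–C2 and then C6–C7. The closest known reaction type is the sequential opening of 1,2:4,5-diepoxypentane by two different lithiated 2-substituted 1,3-dithianes. No ring is closed and no stereocentre is made, because the C3–O and C5–O bonds of 5 are never broken and both carbinol configurations pass unchanged into 14. Regioselectivity for the terminal carbon follows from the steric bias of a monosubstituted oxirane toward a bulky tertiary carbanion. Mono-opening in the first stage is secured by adding 11 slowly to a fourfold excess of 5, whose homotopic oxirane rings allow only one mono-adduct 12, and the volatile excess is distilled out of the flask before 13 is introduced so that the second nucleophile meets only 12. Deprotonation at the dithiane carbon and not at the OCH2Ph groups rests on the far higher acidity of the doubly sulfur-stabilised benzylic C–H at low temperature.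

Step 8
Reactants: 14 (2R,4R)-1-{2-[4-(benzyloxy)-3-methoxyphenyl]-1,3-dithian-2-yl}-5-{2-[4-(benzyloxy)-3,5-dimethoxyphenyl]-1,3-dithian-2-yl}pentane-2,4-diol
Product: 15 (3S,5S)-1-(4-hydroxy-3-methoxyphenyl)-7-(4-hydroxy-3,5-dimethoxyphenyl)heptane-3,5-diol
Conditions: Raney Ni (W-2, large excess), H2 (1 atm), EtOH/THF, rt → 50 °C
Reagents that add atoms: none
Why: Raney nickel desulfurisation (Mozingo-type hydrogenolysis) should cleave the four benzylic C–S bonds to leave C1 and C7 as methylenes while the same nickel surface under H2 hydrogenolyses the two aryl benzyl ethers, the carbinol centres taking no part.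

Compound list
1 | pentane-2,4-dione | CC(=O)CC(C)=O | starting material
2 | chloroacetyl chloride | ClCC(Cl)=O | starting material
3 | 1,5-dichloropentane-2,4-dione | ClCC(=O)CC(=O)CCl | intermediate
4 | (2R,4R)-1,5-dichloropentane-2,4-diol | ClC[C@H](O)C[C@@H](O)CCl | intermediate
5 | (2R,4R)-1,2:4,5-diepoxypentane | C1O[C@@H]1C[C@H]1OC1 | intermediate
6 | 4-(benzyloxy)-3-methoxybenzaldehyde | COc1cc(C=O)ccc1OCc1ccccc1 | starting material
7 | 2-[4-(benzyloxy)-3-methoxyphenyl]-1,3-dithiane | COc1cc(C2SCCCS2)ccc1OCc1ccccc1 | intermediate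
8 | syringaldehyde (4-hydroxy-3,5-dimethoxybenzaldehyde) | COc1cc(C=O)cc(OC)c1O | starting material
9 | 4-(benzyloxy)-3,5-dimethoxybenzaldehyde | COc1cc(C=O)cc(OC)c1OCc1ccccc1 | intermediate
10 | 2-[4-(benzyloxy)-3,5-dimethoxyphenyl]-1,3-dithiane | COc1cc(C2SCCCS2)cc(OC)c1OCc1ccccc1 | intermediate
11 | 2-lithio-2-[4-(benzyloxy)-3-methoxyphenyl]-1,3-dithiane (2-lithio guaiacyl dithiane) | [Li]C1(SCCCS1)c1ccc(OCc2ccccc2)c(OC)c1 | intermediate
12 | lithium (2R)-1-{2-[4-(benzyloxy)-3-methoxyphenyl]-1,3-dithian-2-yl}-3-[(2R)-oxiran-2-yl]propan-2-olate (lithium epoxy alkoxide) | [Li+].COc1cc(C2(C[C@H]([O-])C[C@@H]3CO3)SCCCS2)ccc1OCc1ccccc1 | intermediate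
13 | 2-lithio-2-[4-(benzyloxy)-3,5-dimethoxyphenyl]-1,3-dithiane (2-lithio syringyl dithiane) | [Li]C1(SCCCS1)c1cc(OC)c(OCc2ccccc2)c(OC)c1 | intermediate
14 | (2R,4R)-1-{2-[4-(benzyloxy)-3-methoxyphenyl]-1,3-dithian-2-yl}-5-{2-[4-(benzyloxy)-3,5-dimethoxyphenyl]-1,3-dithian-2-yl}pentane-2,4-diol | COc1cc(C2(C[C@H](O)C[C@@H](O)CC3(c4cc(OC)c(OCc5ccccc5)c(OC)c4)SCCCS3)SCCCS2)ccc1OCc1ccccc1 | intermediate
15 | (3S,5S)-1-(4-hydroxy-3-methoxyphenyl)-7-(4-hydroxy-3,5-dimethoxyphenyl)heptane-3,5-diol | COc1cc(CC[C@H](O)C[C@@H](O)CCc2cc(OC)c(O)c(OC)c2)ccc1O | target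

Total step count: 8
Longest linear sequence: 5 steps (steps 1, 2, 3, 7, 8)

Steps most likely to fail

Step 7. Three processes threaten it: double opening of the bis-epoxide by the first carbanion, carry-over of unremoved bis-epoxide into the second stage so that the second carbanion is consumed in a symmetrical double opening, and stalling of the second opening on the aggregated alkoxide. The fallback gives up the one-flask union for two separate couplings with purification in between. It sets out from 7 and 5: the first opening is run as above but quenched with aqueous NH4Cl, excess 5 is distilled off, and chromatography isolates the epoxy alcohol (2R)-1-{2-[4-(benzyloxy)-3-methoxyphenyl]-1,3-dithian-2-yl}-3-[(2R)-oxiran-2-yl]propan-2-ol F1 free of doubly opened material. F1 is then treated with 13 (2.3 equiv, the first equivalent being spent on the hydroxyl) in THF/DMPU at −78 → 0 °C, and the route is rejoined at 14.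

Step 8. Hydrogenolysis of the benzyl ethers may stay incomplete, and hot Raney nickel may dehydrogenate and rehydrogenate the secondary carbinols and so epimerise C3 and C5. The fallback splits the step into two chemoselective operations. It sets out from 14: nickel boride Ni2B, made in the flask from NiCl2·6H2O and NaBH4 in MeOH/THF at 0 °C, should remove only the sulfur and give (3S,5S)-1-[4-(benzyloxy)-3-methoxyphenyl]-7-[4-(benzyloxy)-3,5-dimethoxyphenyl]heptane-3,5-diol F2. Hydrogenolysis of the now sulfur-free F2 over Pd/C (H2, 1 atm, EtOH/EtOAc, rt) rejoins the route at 15.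

Step 2. Enantio- or diastereocontrol in the double hydrogenation may erode, or hydrodechlorination may compete. The fallback takes both stereocentres from the chiral pool: it uses none of 1 to 4, starts from commercial L-arabitol (OC[C@H](O)C(O)[C@@H](O)CO) and rejoins the route at 5.
- Ketalisation with 3,3-dimethoxypentane (CSA, THF, reflux) should give 1,2:4,5-di-O-(pentan-3-ylidene)-L-arabitol F3, which leaves only the C3 hydroxyl free.
- NaH, CS2 and MeI convert it into O-[1,2:4,5-di-O-(pentan-3-ylidene)-L-arabitol-3-yl] S-methyl carbonodithioate F4.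
- Barton–McCombie deoxygenation (Bu3SnH, AIBN, toluene, 110 °C) gives (4R,4'R)-4,4'-methylenebis(2,2-diethyl-1,3-dioxolane) F5.
- Aqueous HCl in MeOH releases (2R,4R)-pentane-1,2,4,5-tetraol F6.
- Primary-selective tosylation (TsCl 2.1 equiv, Bu2SnO cat., Et3N, CH2Cl2) gives (2R,4R)-2,4-dihydroxypentane-1,5-diyl bis(4-methylbenzenesulfonate) F7.
- K2CO3 in MeOH closes both oxiranes with retention at the carbinol carbons to give 5.

Further compounds
F1 | step 7 | (2R)-1-{2-[4-(benzyloxy)-3-methoxyphenyl]-1,3-dithian-2-yl}-3-[(2R)-oxiran-2-yl]propan-2-ol | COc1cc(C2(C[C@H](O)C[C@@H]3CO3)SCCCS2)ccc1OCc1ccccc1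
F2 | step 8 | (3S,5S)-1-[4-(benzyloxy)-3-methoxyphenyl]-7-[4-(benzyloxy)-3,5-dimethoxyphenyl]heptane-3,5-diol | COc1cc(CC[C@H](O)C[C@@H](O)CCc2cc(OC)c(OCc3ccccc3)c(OC)c2)ccc1OCc1ccccc1
F3 | step 2 | 1,2:4,5-di-O-(pentan-3-ylidene)-L-arabitol | CCC1(CC)OC[C@H](O1)C(O)[C@@H]1COC(CC)(CC)O1
F4 | step 2 | O-[1,2:4,5-di-O-(pentan-3-ylidene)-L-arabitol-3-yl] S-methyl carbonodithioate | CCC1(CC)OC[C@H](O1)C(OC(=S)SC)[C@@H]1COC(CC)(CC)O1
F5 | step 2 | (4R,4'R)-4,4'-methylenebis(2,2-diethyl-1,3-dioxolane) | CCC1(CC)OC[C@H](O1)C[C@@H]1COC(CC)(CC)O1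
F6 | step 2 | (2R,4R)-pentane-1,2,4,5-tetraol | OC[C@H](O)C[C@@H](O)CO
F7 | step 2 | (2R,4R)-2,4-dihydroxypentane-1,5-diyl bis(4-methylbenzenesulfonate) | Cc1ccc(cc1)S(=O)(=O)OC[C@H](O)C[C@@H](O)COS(=O)(=O)c1ccc(C)cc1
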